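(All runs were generated by integration on assumed constants; the scatter is artificial.)

If L had kept its opening pace, the fraction left at any reading would have been a plain exponential of pace times time, so in the earlier runs I watched how far L stayed behind that line.

in all of them: L 0.050 M
- Tuesday's: J 0.073 M; run made earlier
- Monday's: J 0.12 M; run made earlier
- noon: J 0.100 M; time 2.5 min
- midnight: J 0.200 M; time 2.5 min

| run | time / s | L / % | D / % |
|---|---|---|---|
| Tuesday's | 10.0 | 95.9 | 3.9 |
| Tuesday's | 15.0 | 93.9 | 5.5 |
| Tuesday's | 25.0 | 90.1 | 8.9 |
| Tuesday's | 40.0 | 85.2 | 13.6 |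
| Tuesday's | 60.0 | 80.1 | 18.2 |
| Tuesday's | 120 | 66.5 | 26.7 |
| Monday's | 20.0 | 87.5 | 11.8 |
| Monday's | 40.0 | 77.2 | 20.9 |
| Monday's | 50.0 | 73.1 | 25.1 |
| Monday's | 80.0 | 62.0 | 32.6 |
| Monday's | 120 | 50.4 | 39.8 |

(each reading ± 0.3 percentage points)

- the analysis behind the earlier runs scatters by 0.3 percentage points, standard deviation

1. part of the L that has reacted at the end, noon
2. part of the L that has reacted at the end, midnight
3. what raising the concentration of J from its lowest to its highest value here does to the part of the L that has reacted (changes below 5 percentage points count as none) (it falls / no change / it rises)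

I began with the slope at the start. Tuesday's run had 90.1 % of its L left at 25.0 s, and Monday's run had 87.5 % left at 20.0 s:

Tuesday's opening pace = 0.250 min⁻¹
Monday's opening pace = 0.401 min⁻¹

Monday's pace was 1.60 times Tuesday's on 1.64 times the J, so I scaled the pace with the J charge:

noon = 0.343 min⁻¹
midnight = 0.685 min⁻¹

Next came the bend, which I measured as ln(charge/L) divided by opening pace times time:

Tuesday's run at 60.0 s: 0.887
Tuesday's run at 120 s: 0.815
Monday's run at 120 s: 0.833

Monday's figure, on more J, was no lower than Tuesday's, so I used one value for both flasks. Tuesday's fall, carried on straight to 2.5 min, gave 0.779. This kept share is the part of the opening pace held on average up to the reading.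

With it, I reckoned L's half mark in the noon flask at about 2.59 min. I drew no level: Tuesday's L was still falling at its last reading, from 80.1 % to 66.5 %.

noon: L left = exp(−pace × time × share) = 51.3 %, reacted 48.7 %
midnight: L left = 26.3 %, reacted 73.7 %

That is a rise of 25 percentage points, past the 5 points that counts.

The forecast gave 49 % and 74 %, saying “conversion rises with J”, so its third answer was: it rises.

The flasks gave 48.9 % at noon and 72.9 % at midnight, a rise of 24 points, so the third answer is: it rises.

    L + J → Q + D (k = 0.0584 M⁻¹ s⁻¹)
    J + Q ⇌ X, settled at all times (K = 54000 M⁻¹)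
    L + D → E (k = 0.0445 M⁻¹ s⁻¹)
    2 J → Z (k = 0.00650 M⁻¹ s⁻¹)

Those results correspond to kept shares of 0.783 at noon and 0.762 at midnight, against my 0.779. I took the same share to a neighbouring flask, like noon but with 0.025 M of J. That is 0.500 equiv to L, which makes J the limiting reagent by charge. Its opening pace of 0.0857 min⁻¹ and the kept share give 15.4 % reacted at 2.5 min, and the flask gave 15.7 %. There, 84 % of the L stood at the end, and 44 % of the charged J was still there, unbound.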